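The rate constants were set for the occasion, and the outcome is calculated.

A small charge of X, 0.25 M of solid, went into each flask, and the flasks differed in temperature.

in all of them: X 0.25 M; time 5.0 h

| run | temperature |
|---|---|
| Wednesday's | 130 °C |
| Friday's | 70 °C |
| Tuesday's | 110 °C |
| Thursday's | 90 °C |

- which flask leads in amount of G, in percent of the X charged ("all alike" within 1.5 percentage points) (Wednesday's / Friday's / Tuesday's / Thursday's / all alike)
- how much G is there at the end, in percent of the X charged: Wednesday's
- how much G is there at the end, in percent of the X charged: Friday's
- how much G is there at the end, in percent of the X charged: Tuesday's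
- how much G is there at the end, in percent of the X charged: Thursday's

- percent here means X units held: one J.G counts as two
- X is a solid; its amount is given per volume of the solution
- all constants are for 110 °C and move with temperature by the activation energies and enthalpies
- at the start none of X is in solution
- what has only dissolved of X counts as not reacted

    J + G → J.G (k1 = 0.16 /M/min, Ea1 = 85.0 kJ/mol)
    J ⇌ G + Z (K2 = 0.29 M, k2 = 0.043 /min, Ea2 = 104 kJ/mol, ΔH2 = −42.0 kJ/mol)
    J + Z → J.Z (k3 = 0.37 /M/min, Ea3 = 69.0 kJ/mol)
    X ⇌ J, rate k4*(cs4 - [J]) while solid is left; crystals form when [J] > cs4 (cs4 = 0.16 M, k4 = 0.015 /min)
    (constants at 110 °C)

X dissolved to J, J split reversibly into G and Z, and each of these could take up a further J, giving J.G and J.Z. The solution could hold 64.0 % of the charge as J.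

Two numbers puzzled me. From Friday's to Wednesday's the split of J sped up 230 times and the capture of J by G 84 times, so the split gained and heat looked good for G. Yet the equilibrium constant of the split, in units of the charge, fell from 5.39 at Friday's to 1.16 at Tuesday's, so heat looked bad for G.

I reckoned that both held, at different stages. The stages are parted by the feed time, the shortest time in which the solid can enter an empty solution, which is the charge over the top dissolving pace: 1.74 h. Dissolving has no activation energy here. A J lasted 0.388 h against splitting in Tuesday's, shorter than the 1.11 h of dissolving. So I took dissolving for the rate-limiting step in Tuesday's, and I expected the solid to go soon after the feed time, leaving about 3.26 h in which G could be lost. In Friday's that life was 17.4 h, longer than dissolving. So I expected J to pile up in Friday's towards the 64.0 % the solution could hold, and with J below that level G would stay under 18.4 %. I expected control to change hands between these two flasks, so I looked for the lead in Thursday's, though I reached no figure for it.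

The forecast named Thursday's, with 12 % for Wednesday's, 12 % for Friday's, 23 % for Tuesday's and 35 % for Thursday's, at the temperature “where the split is fast enough but the solid lasts most of the run and the erosion has little time to act”.

The flasks gave 10.6 %, 11.9 %, 23.4 % and 35.3 % in that order, and Thursday's led.

In Thursday's, X still stood at 19.1 % after 2.50 h, well past the feed time of 1.74 h, while Tuesday's then stood at 0 %. Thursday's reached 0 % by 5.00 h. The neighbour of Thursday's got 0.062 M of X, a quarter of the charge, so its feed time was 0.431 h. At the end that neighbour held 14.7 % as J.G, 19.4 % as J.Z and 59.7 % as G, against 35.3 % in Thursday's.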